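**Assumption:** gibberellic acid (a bulk fermentation product) is taken as the cheap commercial starting material. "Dihydrogibberellic acid" here means 1,2-dihydrogibberellic acid, i.e. 3β,13-dihydroxy-20-norgibberell-16-ene-7,19-dioic acid 19,10-lactone. The target is read from its SMILES as this compound with an extra 12α-hydroxyl (axial on ring C, cis to the 13-OH, anti to C-16).

## Retrosynthetic overview

1. 6 ⇒ 5 (dihydrogibberellic acid): disconnect the C-12–O bond; forward, a late-stage enzymatic C–H hydroxylation forms the key C–O bond and sets C-12.
2. 5 ⇒ 2: the saturated 3β-alcohol comes from the ring-A enone by one-pot 1,4- then 1,2-hydride delivery, which resets C-3.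
3. 2 ⇒ 1 (gibberellic acid): allylic alcohol oxidation.
4. No ring is built: rings A, B, C, D and the 19,10-lactone are carried intact from 1; only the oxidation levels at C-1 to C-3 and C-12 change.

## Route

Step 1
Reactants: 1 gibberellic acid
Product: 2 3-dehydrogibberellic acid (ring-A 1-en-3-one)
Conditions: activated MnO2 (20 equiv), acetone, 25 °C, 16 h; filter through Celite (acetone–1% AcOH)
Reagents that add atoms: none
Why: MnO2 allylic-alcohol oxidation is chemoselective for the secondary allylic 3-OH (the 13-OH is tertiary; acid, lactone and 16-ene are inert), and it forms no stereocentre because C-3 becomes trigonal and is reset in step 2.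

Step 2
Reactants: 2 3-dehydrogibberellic acid
Product: 5 dihydrogibberellic acid (ring A saturated at C-1/C-2; 3β-OH), via potassium enolate 3 (not isolated), via saturated ketone 4 (not isolated)
Conditions: K[(s-Bu)3BH] (4.5 equiv), THF, −78 °C, 1 h; t-BuOH (1.5 equiv), −78 to −40 °C, 2 h; 1 M aq. HCl to pH 3, 0 °C
Reagents that add atoms: none
Why: Conjugate (1,4) hydride reduction of the β-unsubstituted cyclohexenone gives enolate 3, t-BuOH protonates it at C-2 to ketone 4, and the same bulky borohydride then reduces the 3-ketone by equatorial attack (axial approach on the β-face is blocked by the syn-axial H-1β and H-5β), giving the axial 3β-alcohol in a diastereoselective bulky-hydride ketone reduction.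

Step 3
Reactants: 5 dihydrogibberellic acid
Product: 6 12α-hydroxydihydrogibberellic acid (target; 12-OH cis to 13-OH)
Conditions: resting E. coli cells co-expressing an engineered CYP714A2 variant (membrane anchor truncated), Arabidopsis reductase ATR2 and Bacillus glucose dehydrogenase; NADP+ (cat.), D-glucose (3 equiv), air, potassium phosphate buffer (KH2PO4/K2HPO4, 100 mM, pH 7.4), 2% DMSO, 28 °C, 24 h; acidify to pH 3, EtOAc, reverse-phase chromatography
Reagents that add atoms: dioxygen, O=O
Why: Proposed new method: a laboratory-evolved variant of the plant gibberellin 12α-/13-hydroxylase CYP714A2 is applied to the 19-carbon lactone 5, a substrate class on which it has not been shown; the wild type binds the same bicyclo[3.2.1]octane C/D unit of its 20-carbon gibberellin acid substrates with the axial 12α-hydrogen and the 13-hydrogen over the heme and leaves the 16-ene untouched, so in 5, where C-13 already bears OH, the ferryl-oxo porphyrin radical cation (tetravalent iron) can only abstract the axial 12α-hydrogen and return OH to the same face (radical rebound with retention), setting the 12α stereocentre, while residues of the substrate-recognition sites around ring A are re-tuned by saturation mutagenesis with LC–MS screening to accept the 19,10-lactone and 3β-OH; the closest known reaction type is cytochrome P450 C–H hydroxylation with oxygen rebound, specifically the native 12α-hydroxylation of 20-carbon gibberellin acids by this enzyme.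

## Compound list

1 | gibberellic acid | C=C1C[C@]23C[C@@]1(O)CC[C@H]2[C@@]12C=C[C@H](O)[C@@](C)(C(=O)O1)[C@H]2[C@@H]3C(=O)O | starting material
2 | 3-dehydrogibberellic acid (3-oxo-1-ene) | C=C1C[C@]23C[C@@]1(O)CC[C@H]2[C@@]12C=CC(=O)[C@@](C)(C(=O)O1)[C@H]2[C@@H]3C(=O)O | intermediate
3 | dipotassium 2-en-3-olate 7-carboxylate of 3-dehydrodihydrogibberellic acid (potassium enolate) | [K+].[K+].C=C1C[C@]23C[C@@]1(O)CC[C@H]2[C@@]12CC=C([O-])[C@@](C)(C(=O)O1)[C@H]2[C@@H]3C(=O)[O-] | intermediate
4 | 3-dehydrodihydrogibberellic acid (saturated 3-ketone) | C=C1C[C@]23C[C@@]1(O)CC[C@H]2[C@@]12CCC(=O)[C@@](C)(C(=O)O1)[C@H]2[C@@H]3C(=O)O | intermediate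
5 | dihydrogibberellic acid (3β,13-dihydroxy-20-norgibberell-16-ene-7,19-dioic acid 19,10-lactone) | C=C1C[C@]23C[C@@]1(O)CC[C@H]2[C@@]12CC[C@H](O)[C@@](C)(C(=O)O1)[C@H]2[C@@H]3C(=O)O | intermediate
6 | 12α-hydroxydihydrogibberellic acid (CNP0260503.1) | C=C1C[C@]23C[C@@]1(O)[C@@H](O)C[C@H]2[C@@]12CC[C@H](O)[C@@](C)(C(=O)O1)[C@H]2[C@@H]3C(=O)O | target

## Step count and risks

Total step count: 3. Longest linear sequence: 3.

Steps most likely to fail:

**Step 3 (proposed new step).** The variant may show no turnover on the lactone substrate, or may oxidise C-11, C-15 or the 16-ene instead. The fallback uses known chemistry, sets out from 5 and comes back at 6. Lemieux–Johnson cleavage of the 16-methylene (OsO4 cat., NaIO4, THF–water) gives 16-oxo-17-nordihydrogibberellic acid F1. Condensation with 2-picolylamine (TsOH cat., toluene, 4 Å sieves, 25 °C, kept mild because 13-hydroxy-16-ketones of this ring system are prone to acyloin rearrangement) gives the 16-(pyridin-2-ylmethyl)imine of 17-nordihydrogibberellic acid F2. This is submitted crude to the imine-directed copper/dioxygen β-C–H hydroxylation of ketones (Cu(OTf)2, sodium L-ascorbate (NaC6H7O6), dioxygen, acetone–MeOH, 50 °C; Na4EDTA work-up hydrolyses the imine). C-12 is the only β-methylene within reach, since C-14 lies anti to the imine nitrogen and C-8 has no hydrogen, and the hydrogen syn to C-16 is expected to be replaced, giving 12β-hydroxy-16-oxo-17-nordihydrogibberellic acid F3. Whether the free 13-OH, which sits in the imine plane, helps or blocks this step is uncertain. Non-basic methylenation (Zn, CH2Br2, TiCl4, THF–CH2Cl2), which avoids retro-aldol cleavage of the β-hydroxy ketone, restores the 16-ene and gives 12β-hydroxydihydrogibberellic acid F4. Dess–Martin periodinane (NaHCO3-buffered, CH2Cl2, 0 °C) oxidises both secondary alcohols to 13-hydroxy-3,12-dioxo-20-norgibberell-16-ene-7,19-dioic acid 19,10-lactone F5. K[(s-Bu)3BH] (THF, −78 °C, then aq. HCl) then reduces both ketones by equatorial attack: axial approach at C-12 is blocked by the syn-axial C-10 and at C-3 by H-1β/H-5β, so the axial 12α- and 3β-alcohols of 6 result.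

**Step 2.** The hindered β-carbon next to the quaternary C-10 may divert the borohydride to 1,2-reduction (giving 1 and its 3-epimer), or the in-flask protonation may stall at 4. The fallback sets out from 2 and comes back at 5; it separates the two reductions and puts the C-3 reduction under reagent control. A catalytic copper hydride 1,4-reduction (Cu(OAc)2, 1,2-bis(diphenylphosphino)benzene, (Me2SiH)2O, t-BuOH, toluene, 25 °C, aqueous work-up) delivers isolated 4. An NADPH-dependent ketoreductase selected from a commercial panel for the 3β-alcohol (glucose dehydrogenase recycling, pH 7 buffer, 30 °C) then gives 5. No compound outside the list is made (none F0).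

**Step 1.** The free acid may bind strongly to MnO2 and be recovered poorly, or the enone may degrade on the oxidant. The fallback sets out from 1 and comes back at 5, bypassing 2. It abandons the redox relay for a direct chemoselective hydrogenation: H2 (1 atm, stopped at 1.0 equiv uptake), 5% Pd/CaCO3, THF–pyridine, 0 °C. The amine-poisoned catalyst is intended to favour the ring-A cis-alkene over the 16-methylene and to suppress hydrogenolysis of the allylic lactone. This is kept as a fallback, not the main route, because over-reduction limits the yield and the 16,17-dihydro by-product must be removed by reverse-phase chromatography. No compound outside the list is made (none F0).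

Further compounds
F0 | step 1 | none | none
F0 | step 2 | none | none
F1 | step 3 | 16-oxo-17-nordihydrogibberellic acid | O=C1C[C@]23C[C@@]1(O)CC[C@H]2[C@@]12CC[C@H](O)[C@@](C)(C(=O)O1)[C@H]2[C@@H]3C(=O)O
F2 | step 3 | 16-(pyridin-2-ylmethyl)imine of 17-nordihydrogibberellic acid | C1(=NCc4ccccn4)C[C@]23C[C@@]1(O)CC[C@H]2[C@@]12CC[C@H](O)[C@@](C)(C(=O)O1)[C@H]2[C@@H]3C(=O)O
F3 | step 3 | 12β-hydroxy-16-oxo-17-nordihydrogibberellic acid | O=C1C[C@]23C[C@@]1(O)[C@H](O)C[C@H]2[C@@]12CC[C@H](O)[C@@](C)(C(=O)O1)[C@H]2[C@@H]3C(=O)O
F4 | step 3 | 12β-hydroxydihydrogibberellic acid | C=C1C[C@]23C[C@@]1(O)[C@H](O)C[C@H]2[C@@]12CC[C@H](O)[C@@](C)(C(=O)O1)[C@H]2[C@@H]3C(=O)O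
F5 | step 3 | 13-hydroxy-3,12-dioxo-20-norgibberell-16-ene-7,19-dioic acid 19,10-lactone | C=C1C[C@]23C[C@@]1(O)C(=O)C[C@H]2[C@@]12CCC(=O)[C@@](C)(C(=O)O1)[C@H]2[C@@H]3C(=O)O
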